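The closed vessel called midnight is the very flask asked about, and what interests me is the substrate that appears in none of the columns I can follow.

| flask | substrate | partner | protic impurity | initiator | remark | time |
|---|---|---|---|---|---|---|
| midnight | 20 mM | 0.90 equiv | 10 mM | 10 mol% | the very flask that is asked about, followed so far |  |
| dusk | 40 mM | 0.90 equiv | 10 mM | 10 mol% | run made earlier |  |
| flask | 20 mM | 0.900 equiv | 10.0 mM | 10 mol% |  | 15 d |

- midnight (time / d: side product / %, target / %, substrate / %): 0.625: 21.1, 1.3, 64.9; 1.25: 24.6, 0, 58.9; 3.00: 25.8, 0, 55.2; 8.00: 26.1, 0, 53.6
- dusk (time / d: side product / %, target / %, substrate / %): 1.25: 35.0, 0.1, 49.9; 3.00: 35.6, 0.6, 45.9; 6.00: 32.9, 0.2, 43.4; 15.0: 34.8, 0, 44.9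

(readings scatter by 1 percentage point)

- which holds at 15 d: what has brought the reaction to rest, or that it has not come to rest (it is still moving / all of the substrate has reacted / the partner has run out first)
- side product at 15 d, in percent of the substrate charged

- a species is counted by the substrate in it: one side product counts as two
- the numbers in the tables scatter with a standard deviation of 1 percentage point
- the reaction counts as stopped when no species that holds the substrate changes by six tenths of a point or more over the second half of the time

At 8.00 d, midnight shows target at 0%, and substrate and side product leave 20.3% of the charge unaccounted for. Dusk, with [substrate] at 40 mM instead of 20 mM but the same loading, leaves 20.3% at 15.0 d. So I fold the givens into one dimensionless number, the locked share, 20.0%, which is twice the initiator loading: the part of the charged substrate held out of the substrate and side product columns if each initiator ties up two substrate.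

With target read at 0%, the balance then reads: side product equals the charge minus locked share minus substrate left. With midnight's last substrate reading this gives me 26.4%. Was one number enough? No. Both runs share it, yet they keep 53.6% and 44.9% of substrate, so it gives the sum and the readings must give the split. Dusk's substrate, 43.4% at 6.00 d and 44.9% at 15.0 d, looks at rest to me.

The forecast says the partner has run out first and 26.2%, noting that “Side product has been flat since about 3 d”. My figure stands 0.2 percentage points above it.

The flask gives the partner has run out first and 25.9%.

    partner + protic impurity → quenched reagent (k = 0.0530 M⁻¹ min⁻¹)
    2 initiating radical → ended chains A (k = 6.00 × 10⁶ M⁻¹ s⁻¹)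
    partner + chain carrier → target + initiating radical (k = 1.90 × 10⁵ M⁻¹ min⁻¹)
    substrate + initiating radical → chain carrier (k = 2.60 × 10⁵ M⁻¹ min⁻¹)
    2 chain carrier → ended chains B (k = 1.30 × 10⁸ M⁻¹ s⁻¹)
    substrate + target → side product (k = 0.140 M⁻¹ min⁻¹)
    initiator → 2 initiating radical (k = 8.80 × 10⁻⁴ min⁻¹)
    partner → decomposed reagent (k = 0.0160 min⁻¹)

The partner is the limiting reagent, with 0% of its charge left at 15.0 d. Ended chains B, where each counts as two, stand at 20.0% of the substrate charged at 15.0 d, beside a locked share of 20.0%. A neighbour charged with 25 mol% of initiator has a locked share of 50.0% and keeps 12.2% of its substrate, so the balance gives 37.8%, and that flask ends with side product at 37.8%.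

Readings and results were generated by integration with constants of no real substance; noise was put on by code.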